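**Plan**

- Retrosynthetic cuts, in order: the chalcone Cα=Cβ bond (Claisen–Schmidt); the prenyl C=C (Wittig on a C3–CH2–CHO unit); the pyran C2–C3 bond (6-exo radical conjugate addition); the side-chain C=C (cross-metathesis) and the C4–C4a bond (aromatic Claisen); the O1–C2 bond (O-alkylation).
- Forward: the oxygenated A ring is bought complete. O1–C2 is made first, then C4a–C4, then the acceptor chain; the pyran ring closes last at C2–C3. The prenyl group and then the chalcone are built on the finished chroman.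
- Enabling feature: C2 is a fully substituted carbon bound to the aryl ether oxygen O1, so it is available as an oxygen-stabilised tertiary radical by decarboxylation of an aryloxyisobutyric acid. C3 is one carbon from the future prenyl CH=; at the carboxyl level C3 becomes the β-carbon of a conjugate acceptor, held 6-exo to C2 by the O1–C8a–C4a–C4 unit.
- Stereochemistry: the only stereocentre (C3) is set in the ring closure by a (4R)-4-(diphenylmethyl)oxazolidinone on the acceptor under Lewis-acid chelation. The auxiliary and the carboxyl oxidation level are removed afterwards (thioester, Fukuyama reduction, Wittig).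
- Protection: MOM on the ketone-flanked phenol and on both B-ring phenols, all removed in the last step.

Key step: step 9

Assumptions: compound 1 and both enantiomers of 13 are taken as commercial. The facial sense in step 9 is taken from the chelate model for Lewis-acid-bound N-enoyl-4-(diphenylmethyl)oxazolidinones (attack anti to CHPh2 in the syn-s-cis chelate), which requires the (4R)-auxiliary. Chroman numbering (O1, C2, C3, C4, C4a, C5–C8, C8a) is used throughout.

**Route**

Step 1
Reactants: 1 1-(2,4-dihydroxy-6-methoxyphenyl)ethan-1-one; 2 ethyl 2-bromo-2-methylpropanoate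
Product: 3 ethyl 2-(4-acetyl-3-hydroxy-5-methoxyphenoxy)-2-methylpropanoate
Conditions: K2CO3 (2.2 equiv), 2 (3 equiv), DMF, 70 °C
Reagents that add atoms: ethyl 2-bromo-2-methylpropanoate CCOC(=O)C(C)(C)Br
Why: Williamson O-alkylation should take place at the 4-OH, the more acidic phenol para to the acetyl group, because the 2-OH is tied up in a hydrogen bond to the ketone.

Step 2
Reactants: 3 ethyl 2-(4-acetyl-3-hydroxy-5-methoxyphenoxy)-2-methylpropanoate; 4 allyl bromide
Product: 5 ethyl 2-[4-acetyl-3-(allyloxy)-5-methoxyphenoxy]-2-methylpropanoate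
Conditions: allyl bromide (1.5 equiv), K2CO3 (2 equiv), DMF, 60 °C
Reagents that add atoms: allyl bromide C=CCBr
Why: Williamson etherification of the remaining chelated phenol should proceed with the reactive allylic halide under slightly forcing conditions.

Step 3
Reactants: 5 ethyl 2-[4-acetyl-3-(allyloxy)-5-methoxyphenoxy]-2-methylpropanoate
Product: 7 ethyl 2-(4-acetyl-2-allyl-3-hydroxy-5-methoxyphenoxy)-2-methylpropanoate, via ortho-dienone 6 (not isolated)
Conditions: PhNEt2, 190 °C, sealed tube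
Reagents that add atoms: none
Why: The aromatic Claisen rearrangement can only deliver the allyl group to the one free ortho position (the other carries the acetyl group), and the dienone then tautomerises to the phenol.

Step 4
Reactants: 7 ethyl 2-(4-acetyl-2-allyl-3-hydroxy-5-methoxyphenoxy)-2-methylpropanoate; 8 chloromethyl methyl ether
Product: 9 ethyl 2-[4-acetyl-2-allyl-5-methoxy-3-(methoxymethoxy)phenoxy]-2-methylpropanoate
Conditions: NaH (1.2 equiv), DMF, 0 °C; MOMCl (1.5 equiv), 0 °C to rt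
Reagents that add atoms: chloromethyl methyl ether COCCl
Why: O-alkylation of the sodium phenoxide (MOM protection) masks the phenol that would otherwise close a dihydrobenzofuran by 5-exo oxa-Michael addition once the acceptor chain is in place.

Step 5
Reactants: 9 ethyl 2-[4-acetyl-2-allyl-5-methoxy-3-(methoxymethoxy)phenoxy]-2-methylpropanoate
Product: 10 2-[4-acetyl-2-allyl-5-methoxy-3-(methoxymethoxy)phenoxy]-2-methylpropanoic acid
Conditions: LiOH·H2O (5 equiv), THF/MeOH/H2O 3:1:1, 50 °C; then 1 M HCl to pH 4, 0 °C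
Reagents that add atoms: lithium hydroxide [Li+].[OH-]
Why: Saponification of the hindered ester should proceed cleanly at this stage, where no base-sensitive group is present yet.

Step 6
Reactants: 10 2-[4-acetyl-2-allyl-5-methoxy-3-(methoxymethoxy)phenoxy]-2-methylpropanoic acid; 11 N-hydroxyphthalimide
Product: 12 1,3-dioxoisoindolin-2-yl 2-[4-acetyl-2-allyl-5-methoxy-3-(methoxymethoxy)phenoxy]-2-methylpropanoate
Conditions: DIC (1.2 equiv), DMAP (10 mol%), CH2Cl2, rt
Reagents that add atoms: N-hydroxyphthalimide ON1C(=O)c2ccccc2C1=O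
Why: Carbodiimide (Steglich-type) esterification should convert the tertiary acid into the redox-active ester that later serves as the radical precursor.

Step 7
Reactants: 13 (4R)-4-(diphenylmethyl)oxazolidin-2-one; 14 acryloyl chloride
Product: 15 (4R)-3-acryloyl-4-(diphenylmethyl)oxazolidin-2-one
Conditions: n-BuLi (1.05 equiv), THF, −78 °C; acryloyl chloride (1.2 equiv), −78 to 0 °C
Reagents that add atoms: acryloyl chloride C=CC(Cl)=O
Why: N-acylation of the lithiated oxazolidinone is the standard entry to N-enoyl imides, and the low temperature limits polymerisation of the acrylimide.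

Step 8
Reactants: 12 1,3-dioxoisoindolin-2-yl 2-[4-acetyl-2-allyl-5-methoxy-3-(methoxymethoxy)phenoxy]-2-methylpropanoate; 15 (4R)-3-acryloyl-4-(diphenylmethyl)oxazolidin-2-one
Product: 16 1,3-dioxoisoindolin-2-yl 2-{4-acetyl-2-[(2E)-4-[(4R)-4-(diphenylmethyl)-2-oxooxazolidin-3-yl]-4-oxobut-2-en-1-yl]-5-methoxy-3-(methoxymethoxy)phenoxy}-2-methylpropanoate
Conditions: Hoveyda–Grubbs II (5 mol%), 15 (2.5 equiv), 1,4-benzoquinone (10 mol%), CH2Cl2, 40 °C
Reagents that add atoms: (4R)-3-acryloyl-4-(diphenylmethyl)oxazolidin-2-one C=CC(=O)N1[C@H](C(c2ccccc2)c2ccccc2)COC1=O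
Why: Olefin cross-metathesis of a terminal allylarene with an electron-poor acrylimide should be E-selective, driven by loss of ethene, with benzoquinone suppressing double-bond migration.

Step 9
Reactants: 16 1,3-dioxoisoindolin-2-yl 2-{4-acetyl-2-[(2E)-4-[(4R)-4-(diphenylmethyl)-2-oxooxazolidin-3-yl]-4-oxobut-2-en-1-yl]-5-methoxy-3-(methoxymethoxy)phenoxy}-2-methylpropanoate
Product: 18 (4R)-3-{2-[(3S)-6-acetyl-7-methoxy-5-(methoxymethoxy)-2,2-dimethyl-3,4-dihydro-2H-chromen-3-yl]acetyl}-4-(diphenylmethyl)oxazolidin-2-one, via tertiary aryloxyalkyl radical 17 (not isolated)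
Conditions: Y(OTf)3 (2 equiv), Hantzsch ester (1.5 equiv), Ru(bpy)3(PF6)2 (1 mol%), CH2Cl2/THF 4:1, 450 nm LEDs, −40 °C, degassed
Reagents that add atoms: none
Why: Single-electron reduction of the N-acyloxyphthalimide by photogenerated Ru(I) should cleave the N–O bond and expel CO2 to give the oxygen-stabilised tertiary radical 17, which adds to the β-carbon (C3) of the Y(III)-chelated enoyl imide before the α-imide radical is quenched by hydrogen-atom transfer from the Hantzsch ester. The closest known reaction types are the reductive decarboxylative Giese addition of redox-active esters and the Lewis-acid-chelated β-selective radical conjugate addition to N-enoyl-4-(diphenylmethyl)oxazolidinones. The pyran ring closes in the 6-exo-trig mode and joins the fully substituted C2 to C3. C3 is controlled by the (4R)-diphenylmethyl group, which in the syn-s-cis chelate covers the Re face of C3, so the radical should enter on the Si face and give the (3S) imide, which is the (3R) configuration of the target once the side chain has become prenyl. The step needs exo rather than endo attack, ring closure faster than 1,5-hydrogen transfer from the C4 methylene or reduction of the open radical, and reaction through the chelate only; the polarity match of the nucleophilic α-oxy radical with the Lewis-acid-activated acceptor, the rigid o-phenylene tether with a gem-dimethyl radical centre, and two equivalents of a redox-inert Lewis acid at low temperature should secure these. A minor C3 epimer would be a diastereomer of 18 and removable by chromatography.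

Step 10
Reactants: 18 (4R)-3-{2-[(3S)-6-acetyl-7-methoxy-5-(methoxymethoxy)-2,2-dimethyl-3,4-dihydro-2H-chromen-3-yl]acetyl}-4-(diphenylmethyl)oxazolidin-2-one; 19 ethanethiol
Product: 20 S-ethyl 2-[(3S)-6-acetyl-7-methoxy-5-(methoxymethoxy)-2,2-dimethyl-3,4-dihydro-2H-chromen-3-yl]ethanethioate
Conditions: EtSH (3 equiv), n-BuLi (2.2 equiv), THF, 0 °C; aq. NH4Cl
Reagents that add atoms: ethanethiol CCS
Why: Thiolate transacylation should cleave the unhindered exocyclic imide carbonyl, releasing the auxiliary for recovery and leaving the hindered aryl methyl ketone untouched.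

Step 11
Reactants: 20 S-ethyl 2-[(3S)-6-acetyl-7-methoxy-5-(methoxymethoxy)-2,2-dimethyl-3,4-dihydro-2H-chromen-3-yl]ethanethioate
Product: 21 2-[(3S)-6-acetyl-7-methoxy-5-(methoxymethoxy)-2,2-dimethyl-3,4-dihydro-2H-chromen-3-yl]acetaldehyde
Conditions: Et3SiH (3 equiv), 10% Pd/C (10 mol%), acetone, rt
Reagents that add atoms: none
Why: The Fukuyama reduction should take the thioester to the aldehyde without touching the aryl ketone, which a hydride reagent would not distinguish as reliably.

Step 12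
Reactants: 21 2-[(3S)-6-acetyl-7-methoxy-5-(methoxymethoxy)-2,2-dimethyl-3,4-dihydro-2H-chromen-3-yl]acetaldehyde; 22 isopropyltriphenylphosphonium iodide
Product: 23 1-[(3R)-7-methoxy-5-(methoxymethoxy)-2,2-dimethyl-3-(3-methylbut-2-en-1-yl)-3,4-dihydro-2H-chromen-6-yl]ethan-1-one
Conditions: 22 (1.3 equiv), n-BuLi (1.25 equiv), THF, 0 °C; then 21, −78 to 0 °C
Reagents that add atoms: isopropyltriphenylphosphonium iodide CC(C)[P+](c1ccccc1)(c1ccccc1)c1ccccc1.[I-]
Why: Wittig olefination with the isopropylidene ylide should be selective for the aldehyde over the di-ortho-substituted methyl ketone; the stereocentre is β to the carbonyl and cannot epimerise.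

Step 13
Reactants: 24 2,4-dihydroxybenzaldehyde; 8 chloromethyl methyl ether
Product: 25 2,4-bis(methoxymethoxy)benzaldehyde
Conditions: MOMCl (3 equiv), K2CO3 (4 equiv), acetone, reflux
Reagents that add atoms: chloromethyl methyl ether COCCl
Why: Double O-alkylation (MOM protection) keeps the aldehyde electrophilic in the base-mediated condensation, where free phenoxides would deactivate it.

Step 14
Reactants: 23 1-[(3R)-7-methoxy-5-(methoxymethoxy)-2,2-dimethyl-3-(3-methylbut-2-en-1-yl)-3,4-dihydro-2H-chromen-6-yl]ethan-1-one; 25 2,4-bis(methoxymethoxy)benzaldehyde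
Product: 26 (2E)-3-[2,4-bis(methoxymethoxy)phenyl]-1-[(3R)-7-methoxy-5-(methoxymethoxy)-2,2-dimethyl-3-(3-methylbut-2-en-1-yl)-3,4-dihydro-2H-chromen-6-yl]prop-2-en-1-one
Conditions: KOH (50% aq., 10 equiv), EtOH, rt
Reagents that add atoms: 2,4-bis(methoxymethoxy)benzaldehyde COCOc1ccc(C=O)c(OCOC)c1
Why: Claisen–Schmidt condensation of the methyl ketone with the non-enolisable aldehyde should give the E-chalcone, and the protected ortho oxygen prevents flavanone formation under base.

Step 15
Reactants: 26 (2E)-3-[2,4-bis(methoxymethoxy)phenyl]-1-[(3R)-7-methoxy-5-(methoxymethoxy)-2,2-dimethyl-3-(3-methylbut-2-en-1-yl)-3,4-dihydro-2H-chromen-6-yl]prop-2-en-1-one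
Product: 27 (2E)-3-(2,4-dihydroxyphenyl)-1-[(3R)-5-hydroxy-7-methoxy-2,2-dimethyl-3-(3-methylbut-2-en-1-yl)-3,4-dihydro-2H-chromen-6-yl]prop-2-en-1-one
Conditions: 3 M aq. HCl/MeOH 1:5, 40 °C, monitored and stopped at full conversion
Reagents that add atoms: none
Why: Acid-catalysed acetal exchange with methanol should remove all three MOM ethers, as is usual for prenylated 2'-hydroxychalcones, without disturbing the chroman stereocentre.

**Compound list**

1 | 1-(2,4-dihydroxy-6-methoxyphenyl)ethan-1-one | CC(=O)c1c(O)cc(O)cc1OC | starting material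
2 | ethyl 2-bromo-2-methylpropanoate | CCOC(=O)C(C)(C)Br | starting material
3 | ethyl 2-(4-acetyl-3-hydroxy-5-methoxyphenoxy)-2-methylpropanoate | CCOC(=O)C(C)(C)Oc1cc(O)c(C(C)=O)c(OC)c1 | intermediate
4 | allyl bromide | C=CCBr | starting material
5 | ethyl 2-[4-acetyl-3-(allyloxy)-5-methoxyphenoxy]-2-methylpropanoate | CCOC(=O)C(C)(C)Oc1cc(OCC=C)c(C(C)=O)c(OC)c1 | intermediate
6 | ethyl 2-[(4-acetyl-6-allyl-3-methoxy-5-oxocyclohexa-1,3-dien-1-yl)oxy]-2-methylpropanoate (ortho-dienone, not isolated) | CCOC(=O)C(C)(C)OC1=CC(OC)=C(C(C)=O)C(=O)C1CC=C | intermediate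
7 | ethyl 2-(4-acetyl-2-allyl-3-hydroxy-5-methoxyphenoxy)-2-methylpropanoate | CCOC(=O)C(C)(C)Oc1cc(OC)c(C(C)=O)c(O)c1CC=C | intermediate
8 | chloromethyl methyl ether | COCCl | starting material
9 | ethyl 2-[4-acetyl-2-allyl-5-methoxy-3-(methoxymethoxy)phenoxy]-2-methylpropanoate | CCOC(=O)C(C)(C)Oc1cc(OC)c(C(C)=O)c(OCOC)c1CC=C | intermediate
10 | 2-[4-acetyl-2-allyl-5-methoxy-3-(methoxymethoxy)phenoxy]-2-methylpropanoic acid | OC(=O)C(C)(C)Oc1cc(OC)c(C(C)=O)c(OCOC)c1CC=C | intermediate
11 | N-hydroxyphthalimide | ON1C(=O)c2ccccc2C1=O | starting material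
12 | 1,3-dioxoisoindolin-2-yl 2-[4-acetyl-2-allyl-5-methoxy-3-(methoxymethoxy)phenoxy]-2-methylpropanoate | O=C1c2ccccc2C(=O)N1OC(=O)C(C)(C)Oc1cc(OC)c(C(C)=O)c(OCOC)c1CC=C | intermediate
13 | (4R)-4-(diphenylmethyl)oxazolidin-2-one | O=C1N[C@H](C(c2ccccc2)c2ccccc2)CO1 | starting material
14 | acryloyl chloride | C=CC(Cl)=O | starting material
15 | (4R)-3-acryloyl-4-(diphenylmethyl)oxazolidin-2-one | C=CC(=O)N1[C@H](C(c2ccccc2)c2ccccc2)COC1=O | intermediate
16 | 1,3-dioxoisoindolin-2-yl 2-{4-acetyl-2-[(2E)-4-[(4R)-4-(diphenylmethyl)-2-oxooxazolidin-3-yl]-4-oxobut-2-en-1-yl]-5-methoxy-3-(methoxymethoxy)phenoxy}-2-methylpropanoate | O=C1c2ccccc2C(=O)N1OC(=O)C(C)(C)Oc1cc(OC)c(C(C)=O)c(OCOC)c1C/C=C/C(=O)N1[C@H](C(c2ccccc2)c2ccccc2)COC1=O | intermediate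
17 | 2-aryloxyprop-2-yl radical formed from 16 by loss of CO2 and phthalimide (not isolated) | C[C](C)Oc1cc(OC)c(C(C)=O)c(OCOC)c1C/C=C/C(=O)N1[C@H](C(c2ccccc2)c2ccccc2)COC1=O | intermediate
18 | (4R)-3-{2-[(3S)-6-acetyl-7-methoxy-5-(methoxymethoxy)-2,2-dimethyl-3,4-dihydro-2H-chromen-3-yl]acetyl}-4-(diphenylmethyl)oxazolidin-2-one | COCOc1c(C(C)=O)c(OC)cc2c1C[C@@H](CC(=O)N1[C@H](C(c3ccccc3)c3ccccc3)COC1=O)C(C)(C)O2 | intermediate
19 | ethanethiol | CCS | starting material
20 | S-ethyl 2-[(3S)-6-acetyl-7-methoxy-5-(methoxymethoxy)-2,2-dimethyl-3,4-dihydro-2H-chromen-3-yl]ethanethioate | COCOc1c(C(C)=O)c(OC)cc2c1C[C@@H](CC(=O)SCC)C(C)(C)O2 | intermediate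
21 | 2-[(3S)-6-acetyl-7-methoxy-5-(methoxymethoxy)-2,2-dimethyl-3,4-dihydro-2H-chromen-3-yl]acetaldehyde | COCOc1c(C(C)=O)c(OC)cc2c1C[C@@H](CC=O)C(C)(C)O2 | intermediate
22 | isopropyltriphenylphosphonium iodide | CC(C)[P+](c1ccccc1)(c1ccccc1)c1ccccc1.[I-] | starting material
23 | 1-[(3R)-7-methoxy-5-(methoxymethoxy)-2,2-dimethyl-3-(3-methylbut-2-en-1-yl)-3,4-dihydro-2H-chromen-6-yl]ethan-1-one | COCOc1c(C(C)=O)c(OC)cc2c1C[C@@H](CC=C(C)C)C(C)(C)O2 | intermediate
24 | 2,4-dihydroxybenzaldehyde | O=Cc1ccc(O)cc1O | starting material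
25 | 2,4-bis(methoxymethoxy)benzaldehyde | COCOc1ccc(C=O)c(OCOC)c1 | intermediate
26 | (2E)-3-[2,4-bis(methoxymethoxy)phenyl]-1-[(3R)-7-methoxy-5-(methoxymethoxy)-2,2-dimethyl-3-(3-methylbut-2-en-1-yl)-3,4-dihydro-2H-chromen-6-yl]prop-2-en-1-one | COCOc1ccc(/C=C/C(=O)c2c(OC)cc3c(c2OCOC)C[C@@H](CC=C(C)C)C(C)(C)O3)c(OCOC)c1 | intermediate
27 | (2E)-3-(2,4-dihydroxyphenyl)-1-[(3R)-5-hydroxy-7-methoxy-2,2-dimethyl-3-(3-methylbut-2-en-1-yl)-3,4-dihydro-2H-chromen-6-yl]prop-2-en-1-one | COc1cc2c(c(O)c1C(=O)/C=C/c1ccc(O)cc1O)C[C@@H](CC=C(C)C)C(C)(C)O2 | target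

**Summary**

Total step count: 15. Longest linear sequence: 13 steps (steps 1–6, 8–12, 14, 15); steps 7 and 13 prepare the two side components.

**Steps most likely to fail**

1. Step 9 (key step). Part of the substrate may react through the unchelated rotamer, which would erode facial control. The Lewis acid may ionise the activated ester or strip the MOM ether before the radical forms. 1,5-Hydrogen transfer from the C4 methylene may compete with ring closure. Fallback, setting out from 12 and returning at 18: cross-metathesis of 12 with methyl acrylate (Hoveyda–Grubbs II, CH2Cl2, 40 °C) should give 1,3-dioxoisoindolin-2-yl 2-{4-acetyl-5-methoxy-2-[(2E)-4-methoxy-4-oxobut-2-en-1-yl]-3-(methoxymethoxy)phenoxy}-2-methylpropanoate F1. Lewis-acid-free reductive photoredox cyclisation (Ru(bpy)3(PF6)2, Hantzsch ester, CH2Cl2, blue LEDs, rt) should give racemic methyl 2-[6-acetyl-7-methoxy-5-(methoxymethoxy)-2,2-dimethyl-3,4-dihydro-2H-chromen-3-yl]acetate F2. Saponification (LiOH, THF/H2O) should give racemic 2-[6-acetyl-7-methoxy-5-(methoxymethoxy)-2,2-dimethyl-3,4-dihydro-2H-chromen-3-yl]acetic acid F3. Mixed-anhydride acylation of 13 (PivCl, Et3N, LiCl, THF) should then give 18 together with its C3 epimer (4R)-3-{2-[(3R)-6-acetyl-7-methoxy-5-(methoxymethoxy)-2,2-dimethyl-3,4-dihydro-2H-chromen-3-yl]acetyl}-4-(diphenylmethyl)oxazolidin-2-one F4, from which 18 is separated by chromatography or crystallisation. The stereocentre then comes from resolution through the auxiliary and not from induction.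

2. Step 8. The allylarene double bond may migrate into conjugation with the ring through ruthenium hydride species, and turnover with the bulky acrylimide may be slow, so that homodimerisation dominates. Fallback, setting out from 12 and returning at 16: Lemieux–Johnson cleavage of 12 (OsO4 cat., NaIO4, 2,6-lutidine, dioxane/H2O) should give 1,3-dioxoisoindolin-2-yl 2-[4-acetyl-5-methoxy-3-(methoxymethoxy)-2-(2-oxoethyl)phenoxy]-2-methylpropanoate F5. Horner–Wadsworth–Emmons olefination under Masamune–Roush conditions (LiCl, iPr2NEt, MeCN, 0 °C) with diethyl {2-[(4R)-4-(diphenylmethyl)-2-oxooxazolidin-3-yl]-2-oxoethyl}phosphonate F6 should then give 16 as the E-isomer. F6 is made from 13 and diethylphosphonoacetic acid (PivCl, Et3N, LiCl, THF).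

3. Step 15. Under the acid needed for the two unactivated B-ring MOM ethers, the freed 2'-hydroxychalcone may close to the flavanone by oxa-Michael addition, and HCl, water or methanol may add across the prenyl double bond. Fallback, setting out from 23 and returning at 27: only the ketone-flanked MOM ether of 23 is removed under mild conditions (PPTS, MeOH, 50 °C) to give 1-[(3R)-5-hydroxy-7-methoxy-2,2-dimethyl-3-(3-methylbut-2-en-1-yl)-3,4-dihydro-2H-chromen-6-yl]ethan-1-one F7. Claisen–Schmidt condensation (KOH, EtOH, rt) with 2,4-bis(allyloxy)benzaldehyde F8 (from 24 and allyl bromide 4, K2CO3, DMF) should give (2E)-3-[2,4-bis(allyloxy)phenyl]-1-[(3R)-5-hydroxy-7-methoxy-2,2-dimethyl-3-(3-methylbut-2-en-1-yl)-3,4-dihydro-2H-chromen-6-yl]prop-2-en-1-one F9. Both allyl ethers are then removed under neutral conditions (Pd(PPh3)4 5 mol%, morpholine, THF, rt) to give 27.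

**Further compounds**

F1 | step 9 | 1,3-dioxoisoindolin-2-yl 2-{4-acetyl-5-methoxy-2-[(2E)-4-methoxy-4-oxobut-2-en-1-yl]-3-(methoxymethoxy)phenoxy}-2-methylpropanoate | O=C1c2ccccc2C(=O)N1OC(=O)C(C)(C)Oc1cc(OC)c(C(C)=O)c(OCOC)c1C/C=C/C(=O)OC
F2 | step 9 | racemic methyl 2-[6-acetyl-7-methoxy-5-(methoxymethoxy)-2,2-dimethyl-3,4-dihydro-2H-chromen-3-yl]acetate | COCOc1c(C(C)=O)c(OC)cc2c1CC(CC(=O)OC)C(C)(C)O2
F3 | step 9 | racemic 2-[6-acetyl-7-methoxy-5-(methoxymethoxy)-2,2-dimethyl-3,4-dihydro-2H-chromen-3-yl]acetic acid | COCOc1c(C(C)=O)c(OC)cc2c1CC(CC(=O)O)C(C)(C)O2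
F4 | step 9 | (4R)-3-{2-[(3R)-6-acetyl-7-methoxy-5-(methoxymethoxy)-2,2-dimethyl-3,4-dihydro-2H-chromen-3-yl]acetyl}-4-(diphenylmethyl)oxazolidin-2-one | COCOc1c(C(C)=O)c(OC)cc2c1C[C@H](CC(=O)N1[C@H](C(c3ccccc3)c3ccccc3)COC1=O)C(C)(C)O2
F5 | step 8 | 1,3-dioxoisoindolin-2-yl 2-[4-acetyl-5-methoxy-3-(methoxymethoxy)-2-(2-oxoethyl)phenoxy]-2-methylpropanoate | O=CCc1c(OC(C)(C)C(=O)ON2C(=O)c3ccccc3C2=O)cc(OC)c(C(C)=O)c1OCOC
F6 | step 8 | diethyl {2-[(4R)-4-(diphenylmethyl)-2-oxooxazolidin-3-yl]-2-oxoethyl}phosphonate | CCOP(=O)(OCC)CC(=O)N1[C@H](C(c2ccccc2)c2ccccc2)COC1=O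
F7 | step 15 | 1-[(3R)-5-hydroxy-7-methoxy-2,2-dimethyl-3-(3-methylbut-2-en-1-yl)-3,4-dihydro-2H-chromen-6-yl]ethan-1-one | COc1cc2c(c(O)c1C(C)=O)C[C@@H](CC=C(C)C)C(C)(C)O2
F8 | step 15 | 2,4-bis(allyloxy)benzaldehyde | C=CCOc1ccc(C=O)c(OCC=C)c1
F9 | step 15 | (2E)-3-[2,4-bis(allyloxy)phenyl]-1-[(3R)-5-hydroxy-7-methoxy-2,2-dimethyl-3-(3-methylbut-2-en-1-yl)-3,4-dihydro-2H-chromen-6-yl]prop-2-en-1-one | COc1cc2c(c(O)c1C(=O)/C=C/c1ccc(OCC=C)cc1OCC=C)C[C@@H](CC=C(C)C)C(C)(C)O2
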